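## Structural features

The target 5 is a single 25-membered ring. It consists of the lactone oxygen, the carbonyl carbon C1, and an unbroken, unbranched run of 23 methylene groups, C2 to C24, with C24 bound to the ring oxygen. There is no stereocentre, double bond or substituent, so only connectivity has to be controlled. The only functional group is the ester. It tolerates acid, mild reductants and low-valent late-metal catalysts, but not hydride, alkali metals, organolithium or Grignard reagents, or hot aqueous base. A ring of this size has no angle or transannular strain and holds the ester in its preferred Z conformation. Closure therefore costs entropy only: two ends that are 24 bonds apart must meet before either finds another molecule. The second difficulty is supply, because a C24 chain with two different ends is not an article of commerce and must be joined from shorter pieces. Of the 25 ring bonds, 22 are indistinguishable CH2–CH2 bonds (C2–C3 to C23–C24), and a closure that joins two sp3 carbons directly at one of them leaves nothing to remove. The key step exploits the C12–C13 bond, which lies across the ring from the O–C1 bond. Cutting it divides the skeleton into two C12 halves, C1–C12 and C13–C24, whose new ends are both primary halides of the same polarity, and both halves are commercial omega-bromo C12 compounds.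

## Logic of the disconnections

**5 to 4.** The C12–C13 bond is cut and each carbon receives an iodine atom.
- In one sentence: a nickel-catalysed reductive coupling of the two primary alkyl iodide ends of 4 closes the 25-membered ring at C12–C13.
- The cut is placed here because it is the only CH2–CH2 bond whose scission gives two C12 halves of commercial length. It is also as far from the ester as the ring allows, so neither reacting carbon is perturbed by the carbonyl group.
- The gain is large. One operation both joins the chain and closes the ring, the two new ends need no differentiation, and the product appears at its final oxidation level.
- The forward step must unite two electrophilic carbons of like polarity by reduction, within one molecule, beside an ester, and without beta-hydride elimination. This calls for a tridentate ligand on nickel and pseudo-dilution.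

**4 to 3.** The two carbon–iodine bonds at C12 and C13 are exchanged for carbon–bromine bonds.
- Commerce offers the bromides, whereas low-valent nickel consumes iodides much faster, and slow addition depends on that speed.
- Nothing changes in the skeleton.
- The exchange must be complete at both ends, because mixed halides could not be separated.

**3 to 1 and 2.** The acyl–oxygen bond O–C1 is cut.
- The ester bond is the cheapest bond of the ring, and here it serves only as an intermolecular link at normal concentration.
- The gain is two commercial C12 pieces and no protecting group.
- The medium must be non-basic, so that no carboxylate can displace a bromide.

## Other disconnections considered

Alternative 1: the cut is the acyl–oxygen bond O–C1, the first that comes to mind. The forward key step is macrolactonisation of 24-hydroxytetracosanoic acid A1 under Yamaguchi or Shiina activation at high dilution.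
- The closure is dependable for a strain-free ring, but the cut removes one bond and leaves the whole supply problem untouched.
- A1 would have to be assembled by a carbon–carbon coupling of two C12 pieces with differentiated, protected ends, followed by deprotection and oxidation-state changes.
- The easiest bond of the molecule would be spent on the hardest operation, with a stoichiometric activating reagent and the same dilution.
- The step count would be roughly double that of the chosen plan.

Alternative 2: the cut is a ring alkene placed at C10–C11. The forward key step is ring-closing metathesis of pentadec-14-enyl undec-10-enoate A3 with second-generation Grubbs catalyst to tetracos-10-en-24-olide A4, followed by hydrogenation.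
- Metathesis expels two carbons as ethylene, so the diene needs 26 carbons, and the commercial C11 alkenyl pieces fall short.
- Pentadec-14-en-1-ol A2 would first have to be made by chain extension.
- Alkene migration by ruthenium hydride species before closure would shorten the ring by single CH2 units. In a featureless polymethylene series such homologues cannot be separated.
- The alkene serves only the closure and costs a further step to erase.
- This is also the second route most chemists would draw.

Alternative 3: the cut is again C12–C13, but at the alkyne oxidation level. The forward key step is the Glaser–Eglinton coupling (Cu(OAc)2, pyridine, slow addition) of dodec-11-ynyl dodec-11-ynoate A7 to tetracosa-11,13-diyn-24-olide A8, followed by exhaustive hydrogenation.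
- This is the strongest competitor, since it is a like-polarity union with a sound record in large-ring closure.
- It cannot deliver a traceless closure, however. Dodec-11-yn-1-ol A5 must be made by alkynylation of a shorter bromo alcohol, and dodec-11-ynoic acid A6 by oxidation of A5.
- Four equivalents of H2 are then needed to remove unsaturation that served only the closure.
- That makes five steps against three, with excess copper salt, for the same bond that the chosen plan forms directly between two sp3 carbons.

Key step: step 3

Remark: 5 has no stereocentre and no double bond, so no SMILES string of the route carries a stereodescriptor. Atom numbers follow the lactone (C1 carbonyl carbon, C24 the OCH2 carbon).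

## Route

Step 1
Reactants: 1 12-bromododecanoic acid; 2 12-bromododecan-1-ol
Product: 3 12-bromododecyl 12-bromododecanoate
Conditions: p-TsOH·H2O (5 mol %), toluene, reflux, Dean–Stark trap
Reagents that add atoms: none
Why: Fischer esterification driven to completion by azeotropic removal of water, which suits a non-volatile acid and alcohol used in equal amounts. The acidic medium keeps 1 protonated, so carboxylate attack on a carbon–bromine bond cannot compete, and primary bromides are stable under these conditions.

Step 2
Reactants: 3 12-bromododecyl 12-bromododecanoate
Product: 4 12-iodododecyl 12-iodododecanoate
Conditions: NaI (6 equiv), acetone, reflux, dark
Reagents that add atoms: sodium iodide, [Na+].[I-]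
Why: Finkelstein reaction, an SN2 halide exchange at two unhindered primary carbons that is pulled forward by precipitation of NaBr from acetone. The ester of a primary long-chain alcohol is not cleaved by iodide at this temperature.

Step 3
Reactants: 4 12-iodododecyl 12-iodododecanoate
Product: 5 24-tetracosanolide (oxacyclopentacosan-2-one)
Conditions: NiCl2(DME) (20 mol %), 4,4',4''-tri-tert-butyl-2,2':6',2''-terpyridine (22 mol %), Mn powder (4 equiv), DMA, 40 °C, Ar; 4 (0.05 M in DMA) added by syringe pump over 24 h, nominal final concentration 5 mM
Reagents that add atoms: none
Why: Proposed new method: the closest known reaction types are the nickel–terpyridine-catalysed reductive dimerisation of primary alkyl halides with Mn and the nickel-catalysed reductive cyclisation of alkyl dihalides to five- and six-membered rings, and what is new is the closure of a large ring. Mn should reduce the divalent nickel precatalyst to a low-valent terpyridine complex that abstracts the iodine atom of one chain end, recombines with the primary radical and, after one more electron from Mn, rests as a monovalent alkylnickel species, which the tridentate ligand shields from beta-hydride elimination and chain walking. This species abstracts iodine from a second carbon–iodine bond and captures the radical so formed, and the trivalent dialkylnickel iodide undergoes reductive elimination to the C(sp3)–C(sp3) bond with return of monovalent nickel iodide, the elementary sequence accepted for terpyridine–nickel alkyl–alkyl couplings. In 4 the second carbon–iodine bond is the far end of the same chain, so the single ring closes end to end: C12 and C13 meet in a 26-membered nickelacycle, which contracts to the 25-membered lactone on reductive elimination. The selectivity that matters is ring closure against chain growth; a ring of this size has no angle or transannular strain and lets the ester keep its Z conformation, so only entropy opposes closure, and effective molarities of the order of 10^-2 M are usual for such rings, well above the millimolar nickel concentration and the still lower stationary concentration of 4 under slow addition. Primary iodides are chosen because their fast reaction with low-valent nickel is what keeps that stationary concentration low. No cross-selectivity is required, since both ends are primary iodides of equal reactivity and any union of the two ends of one molecule gives 5, and the ester, eleven or more bonds away from either reacting carbon, is inert to Mn and to low-valent nickel. No stereocentre is formed, and 5 emerges at its final oxidation level with nothing left to remove.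

## Compound list

1 | 12-bromododecanoic acid | OC(=O)CCCCCCCCCCCBr | starting material
2 | 12-bromododecan-1-ol | OCCCCCCCCCCCCBr | starting material
3 | 12-bromododecyl 12-bromododecanoate | BrCCCCCCCCCCCC(=O)OCCCCCCCCCCCCBr | intermediate
4 | 12-iodododecyl 12-iodododecanoate | ICCCCCCCCCCCC(=O)OCCCCCCCCCCCCI | intermediate
5 | 24-tetracosanolide (oxacyclopentacosan-2-one) | O=C1CCCCCCCCCCCCCCCCCCCCCCCO1 | target

## Step count and least certain steps

Total step count: 3. Longest linear sequence: 3 steps (from 1 or 2 to 5).

**Step 3 (key step, proposed new method).**
- The most likely failure is premature reduction of one chain end. At millimolar nickel concentration, a primary radical that escapes from the metal has time to abstract hydrogen from DMA. A resting alkylnickel end can also be protonated by traces of water. Either event destroys one of the two handles before the ring closes.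
- The second threat is chain growth. If electron transfer from the Mn surface to nickel is slower than the feed, 4 accumulates and intermolecular coupling overtakes closure.
- The fallback uses known chemistry and keeps the C12–C13 cut as a union of like-polarity carbons. It sets out from 4. Kornblum oxidation of both primary iodides (DMSO, NaHCO3, 120 °C) should give the dialdehyde 12-oxododecyl 12-oxododecanoate F1. Intramolecular McMurry coupling (TiCl3(DME)1.5, Zn–Cu couple, DME, reflux, slow addition) is well established for large rings, and an aldehyde pair couples faster than an aldehyde–ester pair. It should give tetracos-12-en-24-olide F2 as an E/Z mixture. Hydrogenation (H2, Pd/C, EtOAc) comes back to the route at 5.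

**Step 1.**
- The most likely failure is incomplete conversion at exact 1:1 stoichiometry, together with slow acid-catalysed self-etherification of the alcohol on prolonged heating. This would carry monofunctional chain ends into the ring closure.
- The fallback builds the ester by redox disproportionation instead of condensation and needs one starting material only. It sets out from 2, which is oxidised (TEMPO cat., PhI(OAc)2, CH2Cl2) to 12-bromododecanal F3. The Tishchenko reaction (Al(OiPr)3 cat., toluene, room temperature) joins two molecules of this aldehyde head to tail and comes back to the route at 3.

**Step 2.**
- The most likely failure is incomplete halide exchange at one of the two ends. The Finkelstein reaction is an equilibrium, and mixed halide ends cannot be removed by chromatography or crystallisation from so long a chain. Ends of unequal reactivity would then let substrate accumulate in step 3.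
- The fallback moves the exchange to the stage of the polar, crystalline C12 pieces, where residual bromide can be removed by recrystallisation. It sets out from 1 and 2, which NaI in refluxing acetone should convert into 12-iodododecanoic acid F4 and 12-iodododecan-1-ol F5. Acid-catalysed azeotropic esterification of the two (p-TsOH·H2O, toluene, Dean–Stark trap, dark) comes back to the route at 4.

## Further compounds

F1 | step 3 | 12-oxododecyl 12-oxododecanoate | O=CCCCCCCCCCCC(=O)OCCCCCCCCCCCC=O
F2 | step 3 | tetracos-12-en-24-olide (E/Z mixture) | O=C1CCCCCCCCCCC=CCCCCCCCCCCCO1
F3 | step 1 | 12-bromododecanal | O=CCCCCCCCCCCCBr
F4 | step 2 | 12-iodododecanoic acid | OC(=O)CCCCCCCCCCCI
F5 | step 2 | 12-iodododecan-1-ol | OCCCCCCCCCCCCI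
A1 | alternative 1 | 24-hydroxytetracosanoic acid | OC(=O)CCCCCCCCCCCCCCCCCCCCCCCO
A2 | alternative 2 | pentadec-14-en-1-ol | OCCCCCCCCCCCCCC=C
A3 | alternative 2 | pentadec-14-enyl undec-10-enoate | C=CCCCCCCCCC(=O)OCCCCCCCCCCCCCC=C
A4 | alternative 2 | tetracos-10-en-24-olide (E/Z mixture) | O=C1CCCCCCCCC=CCCCCCCCCCCCCCO1
A5 | alternative 3 | dodec-11-yn-1-ol | OCCCCCCCCCCC#C
A6 | alternative 3 | dodec-11-ynoic acid | OC(=O)CCCCCCCCCC#C
A7 | alternative 3 | dodec-11-ynyl dodec-11-ynoate | C#CCCCCCCCCCC(=O)OCCCCCCCCCCC#C
A8 | alternative 3 | tetracosa-11,13-diyn-24-olide | O=C1CCCCCCCCCC#CC#CCCCCCCCCCCO1
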